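**Plan**

1. Numbering (farnesane): C1 = CH2Br, C2 = CHOAc, C3 (C15 methyl) = C4, C5 = CH2, ring = C6 (CH), C7 (=C14H2), C8, C9, C10 (CHBr), C11 (CMe2).
2. Retrosynthesis: the ring bond C6–C11 is cut first, tracing C10–Br to a bromonium ion and C7=C14 to an allylsilane; this leaves an acyclic (10R)-10-hydroxy-11-bromide with a (6Z) C14-silyl group. Then C4–C5 and C3–C15 (carbomagnesiation/allylation), C7–C14 (Kumada coupling) and C8–C9 (dianion alkylation) are cut.
3. Forward: the C5–C14 chain comes from methyl acetoacetate and prenyl bromide (6 steps) and (R)-but-3-yne-1,2-diol from a serine-derived glycerate (2 steps); a three-component union and three functional-group steps follow, and the only ring is closed in the last step, which gives the target itself.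
4. Enabling feature: in the cyclohexane the CHBr carbon C10 is bonded to the gem-dimethyl carbon C11, C11 to the side-chain CH C6, and C6 to C7 with the exocyclic methylene. This is the footprint of a C10–C11 bromonium ion opened at its tertiary carbon by a C6=C7 allylsilane.
5. Stereochemistry: C10 from a Shi epoxidation (inverted once, in the key step); C6 from the chair transition state and the (6Z) allylsilane; C2 from the chiral pool; 3Z from a chelated anti-carbomagnesiation; 6Z from a chelated enolate.
6. Helpers: the silyl group on C14 and the oxygen on C10; both leave in the key step.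

Key step: step 13

Remark: the D-fructose-derived Shi ketone is taken to give the (R)-epoxide at the prenyl terminus, by analogy with its (R,R) sense for trans-disubstituted and trisubstituted alkenes.

**Step 1**
Reactants: 1 methyl acetoacetate; 2 1-bromo-3-methylbut-2-ene (prenyl bromide)
Product: 4 methyl 7-methyl-3-oxooct-6-enoate, via acetoacetate dianion 3 (not isolated)
Conditions: NaH, THF, 0 °C; n-BuLi, 0 °C; then 2, 0 °C → rt; 1 M HCl
Reagents that add atoms: none
Why: γ-alkylation of a β-keto ester dianion, in which the more basic terminal carbanion should displace the primary allylic bromide (SN2) and so form C8–C9; no stereocentre is involved.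

**Step 2**
Reactants: 4 methyl 7-methyl-3-oxooct-6-enoate
Product: 6 methyl (2Z)-3-[(diethoxyphosphoryl)oxy]-7-methylocta-2,6-dienoate, via sodium enolate 5 (not isolated)
Conditions: NaH, Et2O, 0 °C; ClP(O)(OEt)2, 0 °C → rt
Reagents that add atoms: diethyl chlorophosphate, CCOP(=O)(Cl)OCC
Why: O-phosphorylation of the sodium enolate, which in ether is chelated between both carbonyl oxygens, should give the (Z)-enol phosphate (phosphate cis to the ester) that later fixes the allylsilane geometry.

**Step 3**
Reactants: 6 methyl (2Z)-3-[(diethoxyphosphoryl)oxy]-7-methylocta-2,6-dienoate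
Product: 7 methyl (2Z)-7-methyl-3-[(trimethylsilyl)methyl]octa-2,6-dienoate
Conditions: Me3SiCH2MgCl, Ni(acac)2 (5 mol %), THF, 0 °C → rt
Reagents that add atoms: (trimethylsilyl)methylmagnesium chloride, C[Si](C)(C)C[Mg]Cl
Why: Kumada-type nickel-catalysed coupling of an enol phosphate proceeds with retention of alkene geometry, so CH2SiMe3 (C14) should end cis to the ester carbon C5 and trans to C8.

**Step 4**
Reactants: 7 methyl (2Z)-7-methyl-3-[(trimethylsilyl)methyl]octa-2,6-dienoate
Product: 8 methyl (2Z)-5-[(2R)-3,3-dimethyloxiran-2-yl]-3-[(trimethylsilyl)methyl]pent-2-enoate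
Conditions: 1,2:4,5-di-O-isopropylidene-β-D-erythro-2,3-hexodiulo-2,6-pyranose (30 mol %), KHSO5 (as 2KHSO5·KHSO4·K2SO4), K2CO3, Bu4NHSO4, MeCN/CH2(OMe)2/aq. Na2B4O7 buffer (pH 10.5), 0 °C
Reagents that add atoms: potassium peroxymonosulfate, [K+].[O-]S(=O)(=O)OO
Why: Shi epoxidation, in which the chiral dioxirane should attack only the electron-rich C10=C11 alkene (the silyl-bearing alkene is an electron-poor enoate at this stage) through the spiro transition state and set C10 as (R).

**Step 5**
Reactants: 8 methyl (2Z)-5-[(2R)-3,3-dimethyloxiran-2-yl]-3-[(trimethylsilyl)methyl]pent-2-enoate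
Product: 9 (2Z)-5-[(2R)-3,3-dimethyloxiran-2-yl]-3-[(trimethylsilyl)methyl]pent-2-en-1-ol
Conditions: i-Bu2AlH (2.2 equiv), CH2Cl2, −78 °C; aq. potassium sodium tartrate
Reagents that add atoms: none
Why: 1,2-reduction of the conjugated ester to the allylic alcohol at −78 °C should leave the trisubstituted epoxide, the alkene geometry and the silane untouched.

**Step 6**
Reactants: 9 (2Z)-5-[(2R)-3,3-dimethyloxiran-2-yl]-3-[(trimethylsilyl)methyl]pent-2-en-1-ol
Product: 11 (2R)-2-{(3Z)-5-bromo-3-[(trimethylsilyl)methyl]pent-3-en-1-yl}-3,3-dimethyloxirane, via allylic mesylate 10 (not isolated)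
Conditions: MsCl, Et3N, THF, −45 °C; then LiBr, THF, −45 → 0 °C; used crude
Reagents that add atoms: lithium bromide, [Li+].[Br-]
Why: mesylation followed by SN2 displacement with bromide at the primary allylic carbon under cold, non-acidic conditions should spare the epoxide and the allylsilane and keep the geometry.

**Step 7**
Reactants: 12 methyl (4S)-2,2-dimethyl-1,3-dioxolane-4-carboxylate (commercial, serine-derived)
Product: 14 (4R)-4-ethynyl-2,2-dimethyl-1,3-dioxolane, via glyceraldehyde acetonide 13 (not isolated)
Conditions: i-Bu2AlH (1.1 equiv), CH2Cl2, −78 °C; then MeOH, K2CO3, dimethyl (1-diazo-2-oxopropyl)phosphonate, −78 °C → rt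
Reagents that add atoms: dimethyl (1-diazo-2-oxopropyl)phosphonate, CC(=O)C(=[N+]=[N-])P(=O)(OC)OC
Why: the ester is reduced to the aldehyde oxidation level and homologated in the same flask by the Ohira–Bestmann reaction without touching the α-stereocentre, whose descriptor changes from S to R only through the CIP priorities.

**Step 8**
Reactants: 14 (4R)-4-ethynyl-2,2-dimethyl-1,3-dioxolane
Product: 15 (2R)-but-3-yne-1,2-diol
Conditions: sulfonic acid resin (H+ form), MeOH, rt
Reagents that add atoms: none
Why: acid-catalysed transacetalisation with methanol removes the acetonide and does not involve the propargylic stereocentre.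

**Step 9**
Reactants: 15 (2R)-but-3-yne-1,2-diol; 11 (2R)-2-{(3Z)-5-bromo-3-[(trimethylsilyl)methyl]pent-3-en-1-yl}-3,3-dimethyloxirane
Product: 17 (2R,3Z,6Z)-9-[(2R)-3,3-dimethyloxiran-2-yl]-3-methyl-7-[(trimethylsilyl)methyl]nona-3,6-diene-1,2-diol, via alkenylmagnesium chelate 16 (not isolated)
Conditions: 15 (1.5 equiv), MeMgBr (4.7 equiv), CuI (15 mol %), THF/Et2O, −10 °C → rt; then 11 (1.0 equiv), −30 → 0 °C; aq. NH4Cl
Reagents that add atoms: methylmagnesium bromide, C[Mg]Br
Why: copper-catalysed anti-carbomagnesiation of the propargylic alkoxide should place the methyl on C3 and magnesium on C4 cis to C2 in a five-membered chelate, and copper-catalysed SN2 allylation of this alkenylmagnesium by the primary allylic bromide (fully substituted γ-carbon) proceeds with retention, which forms C4–C5 and fixes 3Z.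

**Step 10**
Reactants: 17 (2R,3Z,6Z)-9-[(2R)-3,3-dimethyloxiran-2-yl]-3-methyl-7-[(trimethylsilyl)methyl]nona-3,6-diene-1,2-diol
Product: 19 (2R,3Z,6Z)-2-acetoxy-9-[(2R)-3,3-dimethyloxiran-2-yl]-3-methyl-7-[(trimethylsilyl)methyl]nona-3,6-dien-1-yl 4-methylbenzenesulfonate, via primary tosylate 18 (not isolated)
Conditions: TsCl (1.05 equiv), Et3N, Bu2SnO (2 mol %), CH2Cl2, 0 °C; then Ac2O, DMAP (cat.), 0 °C → rt
Reagents that add atoms: 4-methylbenzenesulfonyl chloride, Cc1ccc(cc1)S(=O)(=O)Cl; acetic anhydride, CC(=O)OC(C)=O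
Why: stannylene-catalysed sulfonylation is selective for the primary hydroxyl of a terminal 1,2-diol, and the remaining allylic secondary hydroxyl is then acetylated under DMAP catalysis without change at C2.

**Step 11**
Reactants: 19 (2R,3Z,6Z)-2-acetoxy-9-[(2R)-3,3-dimethyloxiran-2-yl]-3-methyl-7-[(trimethylsilyl)methyl]nona-3,6-dien-1-yl 4-methylbenzenesulfonate
Product: 20 (2R,3Z,6Z)-1-bromo-9-[(2R)-3,3-dimethyloxiran-2-yl]-3-methyl-7-[(trimethylsilyl)methyl]nona-3,6-dien-2-yl acetate
Conditions: LiBr, NaHCO3, acetone, 40 °C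
Reagents that add atoms: lithium bromide, [Li+].[Br-]
Why: Finkelstein-type SN2 displacement of the primary tosylate by bromide under neutral conditions should leave the trisubstituted epoxide, the allylic acetate and C2 untouched.

**Step 12**
Reactants: 20 (2R,3Z,6Z)-1-bromo-9-[(2R)-3,3-dimethyloxiran-2-yl]-3-methyl-7-[(trimethylsilyl)methyl]nona-3,6-dien-2-yl acetate
Product: 21 (2R,3Z,6Z,10R)-1,11-dibromo-10-hydroxy-3,11-dimethyl-7-[(trimethylsilyl)methyl]dodeca-3,6-dien-2-yl acetate
Conditions: MgBr2·OEt2 (2 equiv), Et2O, −30 → 0 °C; pH 7 buffer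
Reagents that add atoms: magnesium bromide diethyl etherate, [Mg+2].[Br-].[Br-].CCOCC
Why: Lewis-acid-assisted anti opening of the trisubstituted epoxide by bromide at the tertiary carbon C11 (Markovnikov, borderline SN2) leaves the C10–O bond and its (R) configuration intact, and ethereal MgBr2 is aprotic and mild enough that the allylsilane should survive.

**Step 13**
Reactants: 21 (2R,3Z,6Z,10R)-1,11-dibromo-10-hydroxy-3,11-dimethyl-7-[(trimethylsilyl)methyl]dodeca-3,6-dien-2-yl acetate
Product: 24 (2R,3Z)-1-bromo-5-[(1R,3S)-3-bromo-2,2-dimethyl-6-methylidenecyclohexyl]-3-methylpent-3-en-2-yl acetate (target), via secondary triflate 22 (not isolated), via bromonium triflate 23 (not isolated)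
Conditions: Tf2O (1.1 equiv), 2,6-di-tert-butyl-4-methylpyridine (3 equiv), CH2Cl2 (0.005 M), −78 → −20 °C; aq. NaHCO3
Reagents that add atoms: none
Why: Proposed new method: Tf2O sulfonylates the only free hydroxyl (C10), and the secondary triflate should ionise with participation of the neighbouring tertiary bromine on C11, which bridges to C10 with inversion and gives bromonium ion 23 with Br anti to the departed oxygen, so that the (10R) carbinol becomes the (10S) C–Br centre. The closest known reaction types are the bromine-assisted ionisation of β-bromo sulfonates to enantiopure bromonium ions, bromonium-initiated cation–olefin cyclisation and allylsilane-terminated cation–olefin cyclisation; their combination with a 1,2-bromine shift is what is new. The C6=C7 allylsilane attacks the tertiary carbon C11 of the bromonium ion anti to bromine and closes the ring C6–C7–C8–C9–C10–C11 in a 6-endo mode at the bromonium ion (endo also with respect to the alkene) through a chair transition state, and the C7 cation, β to silicon, loses Me3Si+ so that only the exocyclic C7=C14 alkene can form. C10 is controlled by the carbinol centre from step 4 (stereospecific inversion), and C6 by the chair with equatorial bromine together with the (6Z) geometry, which puts C5 equatorial and cis to bromine, i.e. (6R). The step needs ring closure to outrun alkene-to-alkene bromonium transfer and proton loss, which the strongly nucleophilic allylsilane held five bonds away and high dilution should secure, and it needs the absence of free acid, which the hindered pyridine secures; the C3=C4 alkene is deactivated by its allylic acetate and cannot reach C11 through a ring of favourable size.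

**Compound list**

1 | methyl acetoacetate | COC(=O)CC(C)=O | starting material
2 | 1-bromo-3-methylbut-2-ene (prenyl bromide) | CC(C)=CCBr | starting material
3 | sodium lithium salt of the 1,3-dianion of methyl acetoacetate | COC(=O)[CH-]C(=O)[CH2-].[Na+].[Li+] | intermediate
4 | methyl 7-methyl-3-oxooct-6-enoate | COC(=O)CC(=O)CCC=C(C)C | intermediate
5 | sodium (Z)-enolate of 4 (enolate oxygen cis to the ester) | COC(=O)/C=C(\[O-])CCC=C(C)C.[Na+] | intermediate
6 | methyl (2Z)-3-[(diethoxyphosphoryl)oxy]-7-methylocta-2,6-dienoate | COC(=O)/C=C(\OP(=O)(OCC)OCC)CCC=C(C)C | intermediate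
7 | methyl (2Z)-7-methyl-3-[(trimethylsilyl)methyl]octa-2,6-dienoate | COC(=O)/C=C(\C[Si](C)(C)C)CCC=C(C)C | intermediate
8 | methyl (2Z)-5-[(2R)-3,3-dimethyloxiran-2-yl]-3-[(trimethylsilyl)methyl]pent-2-enoate | COC(=O)/C=C(\C[Si](C)(C)C)CC[C@H]1OC1(C)C | intermediate
9 | (2Z)-5-[(2R)-3,3-dimethyloxiran-2-yl]-3-[(trimethylsilyl)methyl]pent-2-en-1-ol | OC/C=C(\C[Si](C)(C)C)CC[C@H]1OC1(C)C | intermediate
10 | methanesulfonate of 9 | CS(=O)(=O)OC/C=C(\C[Si](C)(C)C)CC[C@H]1OC1(C)C | intermediate
11 | (2R)-2-{(3Z)-5-bromo-3-[(trimethylsilyl)methyl]pent-3-en-1-yl}-3,3-dimethyloxirane | BrC/C=C(\C[Si](C)(C)C)CC[C@H]1OC1(C)C | intermediate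
12 | methyl (4S)-2,2-dimethyl-1,3-dioxolane-4-carboxylate | COC(=O)[C@@H]1COC(C)(C)O1 | starting material
13 | (4S)-2,2-dimethyl-1,3-dioxolane-4-carbaldehyde | O=C[C@@H]1COC(C)(C)O1 | intermediate
14 | (4R)-4-ethynyl-2,2-dimethyl-1,3-dioxolane | C#C[C@@H]1COC(C)(C)O1 | intermediate
15 | (2R)-but-3-yne-1,2-diol | C#C[C@@H](O)CO | intermediate
16 | (5R)-5-[(bromomagnesiooxy)methyl]-4-methyl-2,5-dihydro-1,2-oxamagnesole (cyclic alkenylmagnesium alkoxide, Mg on C4 cis to C2) | CC1=C[Mg]O[C@H]1CO[Mg]Br | intermediate
17 | (2R,3Z,6Z)-9-[(2R)-3,3-dimethyloxiran-2-yl]-3-methyl-7-[(trimethylsilyl)methyl]nona-3,6-diene-1,2-diol | OC[C@H](O)/C(C)=C\C/C=C(\C[Si](C)(C)C)CC[C@H]1OC1(C)C | intermediate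
18 | (2R,3Z,6Z)-9-[(2R)-3,3-dimethyloxiran-2-yl]-2-hydroxy-3-methyl-7-[(trimethylsilyl)methyl]nona-3,6-dien-1-yl 4-methylbenzenesulfonate | Cc1ccc(cc1)S(=O)(=O)OC[C@H](O)/C(C)=C\C/C=C(\C[Si](C)(C)C)CC[C@H]1OC1(C)C | intermediate
19 | (2R,3Z,6Z)-2-acetoxy-9-[(2R)-3,3-dimethyloxiran-2-yl]-3-methyl-7-[(trimethylsilyl)methyl]nona-3,6-dien-1-yl 4-methylbenzenesulfonate | Cc1ccc(cc1)S(=O)(=O)OC[C@H](OC(C)=O)/C(C)=C\C/C=C(\C[Si](C)(C)C)CC[C@H]1OC1(C)C | intermediate
20 | (2R,3Z,6Z)-1-bromo-9-[(2R)-3,3-dimethyloxiran-2-yl]-3-methyl-7-[(trimethylsilyl)methyl]nona-3,6-dien-2-yl acetate | BrC[C@H](OC(C)=O)/C(C)=C\C/C=C(\C[Si](C)(C)C)CC[C@H]1OC1(C)C | intermediate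
21 | (2R,3Z,6Z,10R)-1,11-dibromo-10-hydroxy-3,11-dimethyl-7-[(trimethylsilyl)methyl]dodeca-3,6-dien-2-yl acetate | BrC[C@H](OC(C)=O)/C(C)=C\C/C=C(\C[Si](C)(C)C)CC[C@@H](O)C(C)(C)Br | intermediate
22 | trifluoromethanesulfonate of 21 at the C10 hydroxyl | BrC[C@H](OC(C)=O)/C(C)=C\C/C=C(\C[Si](C)(C)C)CC[C@@H](OS(=O)(=O)C(F)(F)F)C(C)(C)Br | intermediate
23 | bromonium ion bridging C10 and C11 (C10 S, Br anti to the former C10–O bond), triflate salt | BrC[C@H](OC(C)=O)/C(C)=C\C/C=C(\C[Si](C)(C)C)CC[C@@H]1[Br+]C1(C)C.[O-]S(=O)(=O)C(F)(F)F | intermediate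
24 | (2R,3Z)-1-bromo-5-[(1R,3S)-3-bromo-2,2-dimethyl-6-methylidenecyclohexyl]-3-methylpent-3-en-2-yl acetate | C=C1CC[C@H](Br)C(C)(C)[C@@H]1C/C=C(/C)[C@H](CBr)OC(C)=O | target

**Step count and risks**

Total steps: 13. Longest linear sequence: 11 (steps 1–6 and 9–13).

Steps most likely to fail:

1. Step 13 (Proposed new method). What may go wrong: bromonium transfer between alkenes of different molecules (loss of enantiopurity, oligomers); proton loss from the bromonium ion before capture; elimination of the triflate without bromine participation; protodesilylation by traces of triflic acid.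
 Fallback, from 20 back to 24, using the established ionisation of a β-bromo tertiary ester: epoxide 20 would be opened with Li2NiBr4 in THF, a soft bromide source that should attack the less substituted carbon C10 in an SN2 sense with inversion. This would give the regioisomeric bromohydrin (2R,3Z,6Z,10S)-1,10-dibromo-11-hydroxy-3,11-dimethyl-7-[(trimethylsilyl)methyl]dodeca-3,6-dien-2-yl acetate F1. Its tertiary hydroxyl would be acylated with trifluoroacetic anhydride and pyridine to the tertiary trifluoroacetate F2. SnCl4 in CH2Cl2 at −78 °C would ionise the tertiary ester with bromine participation, and capture by the allylsilane would give 24 with C10 unchanged from F1.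

2. Step 12. What may go wrong: protodesilylation of the allylsilane; Lewis-acid-triggered cyclisation of the epoxide onto the allylsilane; hydride-shift rearrangement of the epoxide; bromide attack at the secondary carbon. A regiochemical leak toward F1 should not cost stereochemistry, because anti opening at either carbon leads, after activation of the hydroxyl, to the same enantiomer of the bromonium ion.
 Fallback, from 20 back to 21: the opening would be done by silyl transfer instead of a magnesium Lewis acid. Me3SiBr with 2,6-di-tert-butylpyridine in CH2Cl2 at −78 °C would give the β-bromo silyl ether F3 (bromide on C11, OSiMe3 on C10), and pyridinium 4-methylbenzenesulfonate in MeOH at 0 °C would unmask the C10 hydroxyl to give 21.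

3. Step 9. What may go wrong: incomplete carbomagnesiation; methyl transfer from residual MeMgBr to the allylic bromide; SN2′ allylation; 1,4-elimination of the silyl-substituted allylic bromide to a diene; opening of the epoxide by magnesium halide.
 Fallback, from 15 and 11 back to 17, separating carbometalation from coupling: the carbomagnesiation of 15 (via 16) would be quenched with I2 to give (2R,3Z)-4-iodo-3-methylbut-3-ene-1,2-diol F4. The diol would be protected with t-BuMe2SiCl and imidazole as the bis-silyl ether F5. Iodine–magnesium exchange with i-PrMgCl·LiCl would give the alkenylmagnesium chloride F6, free of methyl Grignard, and CuI-catalysed allylation with 11 would give the bis-silyl ether F7. Bu4NF in THF would then give 17.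

**Further compounds**

F1 | step 13 | (2R,3Z,6Z,10S)-1,10-dibromo-11-hydroxy-3,11-dimethyl-7-[(trimethylsilyl)methyl]dodeca-3,6-dien-2-yl acetate | BrC[C@H](OC(C)=O)/C(C)=C\C/C=C(\C[Si](C)(C)C)CC[C@H](Br)C(C)(C)O
F2 | step 13 | trifluoroacetate of F1 at the tertiary C11 hydroxyl | BrC[C@H](OC(C)=O)/C(C)=C\C/C=C(\C[Si](C)(C)C)CC[C@H](Br)C(C)(C)OC(=O)C(F)(F)F
F3 | step 12 | trimethylsilyl ether of 21 at the C10 hydroxyl | BrC[C@H](OC(C)=O)/C(C)=C\C/C=C(\C[Si](C)(C)C)CC[C@@H](O[Si](C)(C)C)C(C)(C)Br
F4 | step 9 | (2R,3Z)-4-iodo-3-methylbut-3-ene-1,2-diol | OC[C@H](O)/C(C)=C\I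
F5 | step 9 | bis(tert-butyldimethylsilyl) ether of F4 | CC(C)(C)[Si](C)(C)OC[C@H](O[Si](C)(C)C(C)(C)C)/C(C)=C\I
F6 | step 9 | (Z)-alkenylmagnesium chloride from F5 (Mg in place of I) | CC(C)(C)[Si](C)(C)OC[C@H](O[Si](C)(C)C(C)(C)C)/C(C)=C\[Mg]Cl
F7 | step 9 | bis(tert-butyldimethylsilyl) ether of 17 | CC(C)(C)[Si](C)(C)OC[C@H](O[Si](C)(C)C(C)(C)C)/C(C)=C\C/C=C(\C[Si](C)(C)C)CC[C@H]1OC1(C)C
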